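Ring B, the enolised cyclohexanetrione, is disconnected at two C–C bonds: from the bridge-bearing carbon to the enol carbon next to the quaternary centre, and from the neighbouring ring carbonyl carbon to the free CH. The route exploits that this carbonyl carbon, the bridge-bearing carbon, the bridge CH2 and the adjoining phenol oxygen of ring A (the benzene ring) form the O–C(=O)–CH2–CH2 chain of a dihydrocoumarin. In one operation the acetyl enolate of a quaternary (S)-keto ester opens this lactone and the diketone dianion then closes ring B onto the methyl ester. The precursors are 6-hexanoyl-5-hydroxy-7-methoxy-3,4-dihydrocoumarin and methyl (2S)-2-acetyl-2,5-dimethylhex-4-enoate; a single C-butyrylation of ring B completes the route.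

Key step: step 6

Remark: ring B is written throughout in the enol tautomer of the target SMILES; the CIP descriptor of its quaternary carbon is (S) in 10, 11 and 12 and (R) in 14 and 15 only because the butyryl group changes substituent priorities, the spatial arrangement being the same.
Remark: LiN(iPr)2 and LiN(SiMe3)2 are taken as commercial solutions; the chelated phenol of 5 is left free on purpose, since its lithium salt shields the hexanoyl ketone from enolisation and addition in step 6.

Step 1
Reactants: 1 5-methoxyresorcinol; 2 hexanoyl chloride
Product: 3 1-(2,4-dihydroxy-6-methoxyphenyl)hexan-1-one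
Conditions: AlCl3 (3 equiv), PhNO2/CH2Cl2, 0 °C → rt; cold 1 M HCl
Reagents that add atoms: none
Why: Friedel–Crafts acylation of the strongly activated ring should place the ketone between OH and OMe, these two equivalent positions being statistically and sterically preferred over the carbon between the two hydroxyls, whose acylation product is removed by chromatography.

Step 2
Reactants: 3 1-(2,4-dihydroxy-6-methoxyphenyl)hexan-1-one; 4 acrylic acid
Product: 5 6-hexanoyl-5-hydroxy-7-methoxy-3,4-dihydrocoumarin
Conditions: 4 (3 equiv), Amberlyst-15, toluene, 110 °C, Dean–Stark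
Reagents that add atoms: none
Why: Acid-promoted Friedel–Crafts conjugate addition (hydroarylation) of the ring carbon between the two hydroxyls to acrylic acid, followed by lactonisation on the non-chelated hydroxyl, is the known route from phenols to 3,4-dihydrocoumarins, that carbon being favoured by its small neighbours and by the bond fixation of the hydrogen-bonded ketone, and closure on the chelated hydroxyl would give a lactone isomer that opens to the same intermediate in step 6.

Step 3
Reactants: 6 methyl (3R)-3-hydroxybutanoate; 7 prenyl bromide
Product: 8 methyl (2R)-2-[(1R)-1-hydroxyethyl]-5-methylhex-4-enoate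
Conditions: LiN(iPr)2 (2.2 equiv), THF, −78 → −20 °C; 7, DMPU, −78 → −10 °C; aq NH4Cl
Reagents that add atoms: none
Why: Fráter–Seebach alkylation, in which the lithium alkoxide–enolate dianion is a rigid six-membered chelate that the allylic bromide attacks on the face anti to the C3 methyl group, so that the (R)-carbinol centre sets the new C2 centre as (R) (anti product).

Step 4
Reactants: 8 methyl (2R)-2-[(1R)-1-hydroxyethyl]-5-methylhex-4-enoate
Product: 9 methyl (2S)-2-[(1R)-1-hydroxyethyl]-2,5-dimethylhex-4-enoate
Conditions: LiN(iPr)2 (2.3 equiv), THF, −78 → −15 °C; MeI, DMPU, −78 → −10 °C; aq NH4Cl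
Reagents that add atoms: iodomethane, CI
Why: Second Fráter–Seebach alkylation, in which the tetrasubstituted chelated dianion is again attacked anti to the C3 methyl group, on the face that took up prenyl in step 3, so that the order prenyl-then-methyl under control of the (R)-carbinol centre fixes the quaternary carbon as (S), any minor diastereomer being separable at this stage.

Step 5
Reactants: 9 methyl (2S)-2-[(1R)-1-hydroxyethyl]-2,5-dimethylhex-4-enoate
Product: 10 methyl (2S)-2-acetyl-2,5-dimethylhex-4-enoate
Conditions: Dess–Martin periodinane, CH2Cl2, rt
Reagents that add atoms: none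
Why: Dess–Martin oxidation of the secondary alcohol gives the β-keto ester under non-basic conditions that avoid retro-aldol cleavage, the quaternary centre having no α-hydrogen to epimerise and the trisubstituted alkene being inert.

Step 6
Reactants: 5 6-hexanoyl-5-hydroxy-7-methoxy-3,4-dihydrocoumarin; 10 methyl (2S)-2-acetyl-2,5-dimethylhex-4-enoate
Product: 12 debutyryl target (ring B enol bearing one free CH), via open-chain triketo ester 11 (not isolated)
Conditions: 5, LiN(SiMe3)2 (1.0 equiv), THF, −78 °C; added to Li enolate of 10 (2.2 equiv; LiN(iPr)2 2.3 equiv, THF, −78 °C), −78 → −30 °C; then LiN(iPr)2 (2.5 equiv), −78 → 0 °C; cold 1 M HCl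
Reagents that add atoms: none
Why: The acetyl methyl group is the only enolisable site of 10 (the other α-carbon is quaternary), and its lithium enolate adds to the aryl lactone of 5, which is far more electrophilic than the neopentyl-type methyl ester and than the hexanoyl ketone, the latter being masked as its chelated lithium phenoxide; expulsion of the phenoxide gives the diketonate of 11, which surplus enolate deprotonates. Added LiN(iPr)2 then removes a proton from the only free terminus of that diketonate, the CH2 next to the benzylic carbon, and this carbanion attacks the ester carbonyl and expels methoxide. The closest known reaction types are the Claisen acylation of ketone enolates by lactones and the Dieckmann-type closure of β-diketone dianions onto esters used for cyclic triketones and phloroglucinols. Ring B closes in a 6-(enolendo)-exo-trig mode, helped by the gem-disubstituted carbon. No stereocentre is formed, and the quaternary centre, which has no acidic hydrogen and none of whose bonds is broken, is carried through unchanged. The step needs site-selective enolisation, lactone-over-ester acylation and C- over O-cyclisation, which are secured by the blocked quaternary carbon, the phenoxide leaving group and the dianion conditions, and either lactone isomer of 5 would give the same product.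

Step 7
Reactants: 12 debutyryl target; 13 butyryl chloride
Product: 15 target CNP0219201.1, via ring B enol butyrate 14 (not isolated)
Conditions: 13 (1.05 equiv), Et3N (2.2 equiv), CH2Cl2, −20 → 0 °C; then DMAP (0.3 equiv), rt; cold 0.5 M HCl
Reagents that add atoms: none
Why: The ring B enol is a vinylogous carboxylic acid several pKa units more acidic than either ring A phenol (one of which is locked in a hydrogen bond to the hexanoyl ketone), so one equivalent of acid chloride should esterify its triethylammonium enolate first, after which DMAP turns the enol butyrate into an acylpyridinium–enolate pair that recombines at the only free ring B carbon (the known O→C acyl shift of 1,3-dione enol esters, a Fries-type rearrangement), the hydrogen-bonded 2-acyl-1,3-dione anion being the thermodynamic sink that also keeps the amine base away from the phenols.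

Compound list
1 | 5-methoxyresorcinol (5-methoxybenzene-1,3-diol) | COc1cc(O)cc(O)c1 | starting material
2 | hexanoyl chloride | CCCCCC(Cl)=O | starting material
3 | 1-(2,4-dihydroxy-6-methoxyphenyl)hexan-1-one | CCCCCC(=O)c1c(OC)cc(O)cc1O | intermediate
4 | acrylic acid | C=CC(=O)O | starting material
5 | 6-hexanoyl-5-hydroxy-7-methoxy-3,4-dihydrocoumarin (6-hexanoyl-5-hydroxy-7-methoxychroman-2-one) | O=C1CCc2c(O1)cc(OC)c(C(=O)CCCCC)c2O | intermediate
6 | methyl (3R)-3-hydroxybutanoate | COC(=O)C[C@@H](C)O | starting material
7 | prenyl bromide (1-bromo-3-methylbut-2-ene) | CC(C)=CCBr | starting material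
8 | methyl (2R)-2-[(1R)-1-hydroxyethyl]-5-methylhex-4-enoate | COC(=O)[C@H](CC=C(C)C)[C@@H](C)O | intermediate
9 | methyl (2S)-2-[(1R)-1-hydroxyethyl]-2,5-dimethylhex-4-enoate | COC(=O)[C@@](C)(CC=C(C)C)[C@@H](C)O | intermediate
10 | methyl (2S)-2-acetyl-2,5-dimethylhex-4-enoate | COC(=O)[C@@](C)(CC=C(C)C)C(C)=O | intermediate
11 | methyl (2S)-7-(3-hexanoyl-2,6-dihydroxy-4-methoxyphenyl)-2-methyl-2-(3-methylbut-2-en-1-yl)-3,5-dioxoheptanoate (formed in the flask, not isolated) | CCCCCC(=O)c1c(OC)cc(O)c(CCC(=O)CC(=O)[C@](C)(CC=C(C)C)C(=O)OC)c1O | intermediate
12 | debutyryl target, (4S)-2-[(3-hexanoyl-2,6-dihydroxy-4-methoxyphenyl)methyl]-3,5-dihydroxy-4-methyl-4-(3-methylbut-2-en-1-yl)cyclohexa-2,5-dien-1-one | CCCCCC(=O)c1c(OC)cc(O)c(CC2=C(O)[C@@](C)(CC=C(C)C)C(O)=CC2=O)c1O | intermediate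
13 | butyryl chloride (butanoyl chloride) | CCCC(Cl)=O | starting material
14 | ring B enol butyrate of 12 (formed in the flask, not isolated; drawn with the butyrate on the enol oxygen between the free CH and the quaternary carbon, the isomer on the other oxygen flanking the free CH rearranging to the same product; quaternary carbon as in 12) | CCCCCC(=O)c1c(OC)cc(O)c(CC2=C(O)[C@@](C)(CC=C(C)C)C(OC(=O)CCC)=CC2=O)c1O | intermediate
15 | CNP0219201.1, (4R)-2-butanoyl-6-[(3-hexanoyl-2,6-dihydroxy-4-methoxyphenyl)methyl]-3,5-dihydroxy-4-methyl-4-(3-methylbut-2-en-1-yl)cyclohexa-2,5-dien-1-one | CCCCCC(=O)c1c(OC)cc(O)c(CC2=C(O)[C@@](C)(CC=C(C)C)C(O)=C(C(=O)CCC)C2=O)c1O | target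

Total step count: 7
Longest linear sequence: 5 steps (steps 3 to 7, from 6)

Steps most likely to fail

Step 6. The enolate may be consumed by proton transfer, from the lactone α-CH2 or from the diketone as it forms, faster than it acylates, or the diketone may close through an enol oxygen instead of carbon. The fallback sets out from 5 and returns at 12. It separates the two bond formations and replaces the lactone by an acyl donor whose adduct persists until work-up. Ring opening of 5 with MeClAlN(OMe)Me (from AlMe3 and MeNHOMe·HCl, CH2Cl2, 0 °C → rt) should give 3-(3-hexanoyl-2,6-dihydroxy-4-methoxyphenyl)-N-methoxy-N-methylpropanamide F1. Its dilithium bis-phenoxide (LiN(SiMe3)2, THF) would be treated with the lithium enolate of 10 at −78 → 0 °C. The chelated tetrahedral adduct releases triketo ester 11 only on acidic work-up, so no diketone is present to quench the enolate. Isolated 11 would then be cyclised in a separate flask with LiN(iPr)2 (THF, −78 → 0 °C) to give 12.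

Step 2. The ring may be alkylated at the carbon between OH and OMe instead of between the two hydroxyls (poor site selectivity), or the hexanoyl group may be lost by acid-induced retro-acylation. The fallback sets out from 1 and returns at 5. It places the three-carbon unit by directed ortho-metalation and introduces the ketone last. MOMCl and iPr2NEt (CH2Cl2) should give 1-methoxy-3,5-bis(methoxymethoxy)benzene F2. n-BuLi (THF, 0 °C) lithiates between the two MOM ethers, and DMF then gives 4-methoxy-2,6-bis(methoxymethoxy)benzaldehyde F3. Wittig olefination with Ph3P=CHCO2Me gives methyl (E)-3-[4-methoxy-2,6-bis(methoxymethoxy)phenyl]prop-2-enoate F4. Hydrogenation (H2, Pd/C, EtOAc) gives methyl 3-[4-methoxy-2,6-bis(methoxymethoxy)phenyl]propanoate F5. HCl in MeOH (50 °C), followed by TsOH in toluene (80 °C) to complete ring closure, removes both MOM groups and lactonises to 5-hydroxy-7-methoxy-3,4-dihydrocoumarin F6. Friedel–Crafts acylation with 2 (AlCl3, CH2Cl2, 0 °C → rt) then gives 5; acylation at C8 instead of C6 would give the lactone isomer, which serves equally in step 6.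

Step 7. Butyryl transfer may go to the ring A phenol oxygens instead of ring B (poor chemoselectivity), or the acyl group may stall on an enol oxygen, leaving C-acylation incomplete. The fallback sets out from 12 and returns at 15. It gives up selectivity altogether and acylates every hydroxyl, so that the outcome no longer depends on the relative rates at ring A and ring B. Butyryl chloride 13 (4.5 equiv) with Et3N (6 equiv, CH2Cl2, 0 °C) should give the tetra-O-butyrate of 12 F7. DMAP (0.3 equiv, rt) then shifts the enol butyrate flanking the free CH to carbon and gives the ring B C-butyryl tri-O-butyrate F8. K2CO3 in MeOH (0 °C → rt, then cold 0.5 M HCl) removes the two aryl butyrates and the remaining enol butyrate as methyl butanoate and liberates 15, the C-acyl triketone being inert as its delocalised enolate.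

Further compounds
F1 | step 6 | 3-(3-hexanoyl-2,6-dihydroxy-4-methoxyphenyl)-N-methoxy-N-methylpropanamide | CCCCCC(=O)c1c(OC)cc(O)c(CCC(=O)N(C)OC)c1O
F2 | step 2 | 1-methoxy-3,5-bis(methoxymethoxy)benzene | COCOc1cc(OC)cc(OCOC)c1
F3 | step 2 | 4-methoxy-2,6-bis(methoxymethoxy)benzaldehyde | COCOc1cc(OC)cc(OCOC)c1C=O
F4 | step 2 | methyl (E)-3-[4-methoxy-2,6-bis(methoxymethoxy)phenyl]prop-2-enoate | COCOc1cc(OC)cc(OCOC)c1/C=C/C(=O)OC
F5 | step 2 | methyl 3-[4-methoxy-2,6-bis(methoxymethoxy)phenyl]propanoate | COCOc1cc(OC)cc(OCOC)c1CCC(=O)OC
F6 | step 2 | 5-hydroxy-7-methoxy-3,4-dihydrocoumarin | O=C1CCc2c(O)cc(OC)cc2O1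
F7 | step 7 | tetra-O-butyrate of 12 (both ring A phenols and both ring B enol oxygens esterified; quaternary carbon as in 12) | CCCCCC(=O)c1c(OC)cc(OC(=O)CCC)c(CC2=C(OC(=O)CCC)[C@@](C)(CC=C(C)C)C(OC(=O)CCC)=CC2=O)c1OC(=O)CCC
F8 | step 7 | tri-O-butyrate of the target (butyryl on the ring B carbon; butyrates on both ring A phenols and on the enol oxygen next to the bridge-bearing carbon; quaternary carbon as in 12) | CCCCCC(=O)c1c(OC)cc(OC(=O)CCC)c(CC2=C(OC(=O)CCC)[C@@](C)(CC=C(C)C)C(O)=C(C(=O)CCC)C2=O)c1OC(=O)CCC
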